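**Retrosynthetic overview**
1. The target is reached by removing one silyl group from its silyl ether. The only ring (14-membered) is closed one step earlier, in a single photochemical nickel/iridium step that joins the vinyl group of (R)-(−)-linalool (1) to both ends of a fifteen-carbon (2Z,6E,10Z)-triene.
2. In that step C1–C2 forms by alkoxide-directed allyl insertion and C13–C14 by capture of a photogenerated allyl radical. C15 is bought with 1; C1 is set under control of C15.
3. The triene carries an allylic tert-butyl carbonate at C2, an allyl trifluoroborate at C13 and a silyl ether on the C4 hydroxymethyl group. It comes from geranyl chloride (2): C11=C12 by iodo-olefination then borylmethylation, C5–C6 by enolate alkylation, C3=C4 by an alkoxy-ketone Wittig reaction.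

Numbering used throughout: C1 is the ring CH, C2 the allylic ring CH2 next to it, C3=C4 the olefin bearing CH2OH, C14 the other ring CH2 on C1, C15 the carbinol carbon.

Assumption: commercial (R)-(−)-linalool of at least 98% ee is used, and the minor C1 epimer from step 7 is removed by chromatography.

**Route**

Step 1
Reactants: 2 geranyl chloride [(2E)-1-chloro-3,7-dimethylocta-2,6-diene]
Product: 4 (4E)-6-chloro-4-methylhex-4-enal, via secondary ozonide 3 (not isolated)
Conditions: O3 (1.0 equiv, Sudan Red 7B end-point), CH2Cl2, −78 °C; Me2S, −78 °C to rt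
Reagents that add atoms: ozone, [O-][O+]=O
Why: Criegee ozonolysis with reductive work-up; the electron-rich 6,7-olefin reacts much faster than the 2,3-olefin, which is deactivated by the allylic chlorine, and no stereocentre is formed.

Step 2
Reactants: 4 (4E)-6-chloro-4-methylhex-4-enal
Product: 5 (2E,6Z)-1-chloro-7-iodo-3-methylocta-2,6-diene
Conditions: [Ph3PEt]I, n-BuLi, THF, 0 °C; I2, −78 °C; NaN(SiMe3)2, −20 °C; then 4, −78 to −20 °C
Reagents that add atoms: ethyltriphenylphosphonium iodide, CC[P+](c1ccccc1)(c1ccccc1)c1ccccc1.[I-]; iodine, II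
Why: Stork–Zhao-type Wittig olefination; the α-iodo ylide adds to the aldehyde under kinetic control to give the (Z)-iodoalkene (about 10:1), and the primary allylic chloride does not alkylate the ylide at this temperature.

Step 3
Reactants: 5 (2E,6Z)-1-chloro-7-iodo-3-methylocta-2,6-diene; 6 1-[(tert-butyldimethylsilyl)oxy]propan-2-one
Product: 8 (5E,9Z)-1-[(tert-butyldimethylsilyl)oxy]-10-iodo-6-methylundeca-5,9-dien-2-one, via lithium enolate 7 (not isolated)
Conditions: 6, LiN(i-Pr)2, THF, −78 °C; then 5, DMPU, Bu4NI (10 mol%), −78 to 0 °C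
Reagents that add atoms: none
Why: Kinetic enolate alkylation (SN2); the amide base removes a methyl proton rather than the hindered silyloxymethylene proton, and the enolate displaces the primary allylic chloride without allylic transposition or attack on the alkenyl iodide.

Step 4
Reactants: 8 (5E,9Z)-1-[(tert-butyldimethylsilyl)oxy]-10-iodo-6-methylundeca-5,9-dien-2-one
Product: 9 (2Z,6E,10Z)-3-{[(tert-butyldimethylsilyl)oxy]methyl}-11-iodo-7-methyldodeca-2,6,10-trien-1-ol
Conditions: [Ph3PCH2CH2OH]Br, KN(SiMe3)2 (2.1 equiv), THF, −78 °C; then 8, −78 °C to rt; H2O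
Reagents that add atoms: (2-hydroxyethyl)triphenylphosphonium bromide, OCC[P+](c1ccccc1)(c1ccccc1)c1ccccc1.[Br-]
Why: Wittig olefination of an α-alkoxy ketone with a non-stabilised ylide under lithium-free conditions (Still's Z-selective variant); the silyloxymethyl arm ends up cis to the ylide-derived CH2OH carbon, which is the (2Z) geometry needed for C3=C4.

Step 5
Reactants: 9 (2Z,6E,10Z)-3-{[(tert-butyldimethylsilyl)oxy]methyl}-11-iodo-7-methyldodeca-2,6,10-trien-1-ol
Product: 11 potassium [(2Z,6E,10Z)-10-{[(tert-butyldimethylsilyl)oxy]methyl}-12-hydroxy-2,6-dimethyldodeca-2,6,10-trien-1-yl]trifluoroborate, via allyl pinacol boronate 10 (not isolated)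
Conditions: CH2(Bpin)2 (1.5 equiv), Pd(P(t-Bu)3)2 (5 mol%), KOH (aq), 1,4-dioxane, 25 °C; then KHF2 (aq), MeOH, 0 °C
Reagents that add atoms: bis(pinacolato)borylmethane, CC1(C)OB(CB2OC(C)(C)C(C)(C)O2)OC1(C)C; potassium hydrogen difluoride, [K+].F[H-]F
Why: Suzuki–Miyaura coupling of the geminal bis(boronate) with the alkenyl iodide keeps the (Z)-olefin geometry and installs C13 as an allylic boronate; KHF2 exchange then gives the stable trifluoroborate.

Step 6
Reactants: 11 potassium [(2Z,6E,10Z)-10-{[(tert-butyldimethylsilyl)oxy]methyl}-12-hydroxy-2,6-dimethyldodeca-2,6,10-trien-1-yl]trifluoroborate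
Product: 12 potassium [(2Z,6E,10Z)-12-[(tert-butoxycarbonyl)oxy]-10-{[(tert-butyldimethylsilyl)oxy]methyl}-2,6-dimethyldodeca-2,6,10-trien-1-yl]trifluoroborate
Conditions: Boc2O, DMAP (10 mol%), MeCN, 25 °C
Reagents that add atoms: di-tert-butyl dicarbonate, CC(C)(C)OC(=O)OC(=O)OC(C)(C)C
Why: DMAP-catalysed acylation of the primary allylic alcohol to the carbonate; the trifluoroborate, silyl ether and olefins are inert.

Step 7
Reactants: 1 (R)-(−)-linalool [(3R)-3,7-dimethylocta-1,6-dien-3-ol] (3 equiv); 12 potassium [(2Z,6E,10Z)-12-[(tert-butoxycarbonyl)oxy]-10-{[(tert-butyldimethylsilyl)oxy]methyl}-2,6-dimethyldodeca-2,6,10-trien-1-yl]trifluoroborate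
Product: 13 (2R)-2-[(1R,3Z,7E,11Z)-4-{[(tert-butyldimethylsilyl)oxy]methyl}-8,12-dimethylcyclotetradeca-3,7,11-trien-1-yl]-6-methylhept-5-en-2-ol
Conditions: Ni(cod)2 (20 mol%), 4,4′-di-tert-butyl-2,2′-bipyridine (22 mol%), [Ir(dF(CF3)ppy)2(bpy)]PF6 (2 mol%), 1,4-dioxane/DMA (4:1), 12 added over 16 h (final 2 mM), 450 nm LEDs, 25 °C
Reagents that add atoms: none
Why: Proposed new method: zerovalent nickel ionises the allylic carbonate of 12 (loss of CO2), and the released tert-butoxide deprotonates 1 to give an η3-allyl divalent nickel alkoxide; alkoxide-directed syn migratory insertion of the vinyl group then puts the primary allyl terminus C2 on the internal carbon C1 and nickel on C14 in a five-membered oxanickelacycle, so C1 is never a free radical and cannot cyclise onto the side-chain olefin; the excited iridium photocatalyst oxidises the allyl trifluoroborate to an allyl radical, the alkyl–nickel centre captures it, and C(sp3)–C(sp3) reductive elimination from trivalent nickel at the primary terminus C13 closes the 14-membered ring, after which the reduced photocatalyst returns monovalent nickel to the zerovalent state; C1 is set in the insertion by C15, with the larger 4-methylpent-3-enyl group anti to the incoming allyl carbon and the methyl group gauche, which gives (1R) from (R)-linalool (estimated d.r. 3:1 to 5:1); both olefin geometries should survive because C3=C4 could only scramble through a tertiary σ-allyl and the C13 allyl radical is trapped before it rotates; the closest known reaction types are nickel-catalysed conjunctive 1,2-dicarbofunctionalisation of alkenes bearing a coordinating group with allyl electrophiles, nickel/photoredox single-electron transmetalation of organotrifluoroborates, and Wilke-type ring synthesis from bis-allyl nickel species and an alkene.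

Step 8
Reactants: 13 (2R)-2-[(1R,3Z,7E,11Z)-4-{[(tert-butyldimethylsilyl)oxy]methyl}-8,12-dimethylcyclotetradeca-3,7,11-trien-1-yl]-6-methylhept-5-en-2-ol
Product: 14 (2R)-2-[(1R,3Z,7E,11Z)-4-(hydroxymethyl)-8,12-dimethylcyclotetradeca-3,7,11-trien-1-yl]-6-methylhept-5-en-2-ol (CNP0389814.1)
Conditions: Bu4NF, THF, 0 °C to rt
Reagents that add atoms: none
Why: Fluoride-mediated Si–O cleavage; the tertiary alcohol, the four olefins and both stereocentres are untouched.

**Compound list**
1 | (R)-(−)-linalool, (3R)-3,7-dimethylocta-1,6-dien-3-ol | CC(C)=CCC[C@@](C)(O)C=C | starting material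
2 | geranyl chloride, (2E)-1-chloro-3,7-dimethylocta-2,6-diene | CC(C)=CCC/C(C)=C/CCl | starting material
3 | 3-[(3E)-5-chloro-3-methylpent-3-en-1-yl]-5,5-dimethyl-1,2,4-trioxolane (secondary ozonide, racemic at the ring CH) | CC1(C)OOC(CC/C(C)=C/CCl)O1 | intermediate
4 | (4E)-6-chloro-4-methylhex-4-enal | O=CCC/C(C)=C/CCl | intermediate
5 | (2E,6Z)-1-chloro-7-iodo-3-methylocta-2,6-diene | ClC/C=C(\C)CC/C=C(/C)I | intermediate
6 | 1-[(tert-butyldimethylsilyl)oxy]propan-2-one | CC(=O)CO[Si](C)(C)C(C)(C)C | starting material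
7 | lithium 3-[(tert-butyldimethylsilyl)oxy]prop-1-en-2-olate | [Li+].C=C([O-])CO[Si](C)(C)C(C)(C)C | intermediate
8 | (5E,9Z)-1-[(tert-butyldimethylsilyl)oxy]-10-iodo-6-methylundeca-5,9-dien-2-one | CC(C)(C)[Si](C)(C)OCC(=O)CC/C=C(\C)CC/C=C(/C)I | intermediate
9 | (2Z,6E,10Z)-3-{[(tert-butyldimethylsilyl)oxy]methyl}-11-iodo-7-methyldodeca-2,6,10-trien-1-ol | OC/C=C(\CO[Si](C)(C)C(C)(C)C)CC/C=C(\C)CC/C=C(/C)I | intermediate
10 | (2Z,6E,10Z)-3-{[(tert-butyldimethylsilyl)oxy]methyl}-7,11-dimethyl-12-(4,4,5,5-tetramethyl-1,3,2-dioxaborolan-2-yl)dodeca-2,6,10-trien-1-ol | OC/C=C(\CO[Si](C)(C)C(C)(C)C)CC/C=C(\C)CC/C=C(/C)CB1OC(C)(C)C(C)(C)O1 | intermediate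
11 | potassium [(2Z,6E,10Z)-10-{[(tert-butyldimethylsilyl)oxy]methyl}-12-hydroxy-2,6-dimethyldodeca-2,6,10-trien-1-yl]trifluoroborate | [K+].OC/C=C(\CO[Si](C)(C)C(C)(C)C)CC/C=C(\C)CC/C=C(/C)C[B-](F)(F)F | intermediate
12 | potassium [(2Z,6E,10Z)-12-[(tert-butoxycarbonyl)oxy]-10-{[(tert-butyldimethylsilyl)oxy]methyl}-2,6-dimethyldodeca-2,6,10-trien-1-yl]trifluoroborate | [K+].CC(C)(C)OC(=O)OC/C=C(\CO[Si](C)(C)C(C)(C)C)CC/C=C(\C)CC/C=C(/C)C[B-](F)(F)F | intermediate
13 | (2R)-2-[(1R,3Z,7E,11Z)-4-{[(tert-butyldimethylsilyl)oxy]methyl}-8,12-dimethylcyclotetradeca-3,7,11-trien-1-yl]-6-methylhept-5-en-2-ol | CC(C)=CCC[C@@](C)(O)[C@H]1C/C=C(\CO[Si](C)(C)C(C)(C)C)CC/C=C(\C)CC/C=C(/C)CC1 | intermediate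
14 | (2R)-2-[(1R,3Z,7E,11Z)-4-(hydroxymethyl)-8,12-dimethylcyclotetradeca-3,7,11-trien-1-yl]-6-methylhept-5-en-2-ol | CC(C)=CCC[C@@](C)(O)[C@H]1C/C=C(\CO)CC/C=C(\C)CC/C=C(/C)CC1 | target

**Step count and risks**

Total step count: 8. Longest linear sequence: 8 steps (2 to 14); 1 enters at step 7.

The three steps most likely to fail:

Step 7 (the proposed new ring-forming step). Likely failure modes are direct allyl–allyl coupling of the two ends of 12 to a 12-membered ring, no insertion of the hindered allylic alkoxide, or a low ratio at C1, since C15 distinguishes only a methyl from a primary alkyl group. The fallback uses known reactions only, sets out from 1 and 9 and comes back at 13. Hydroboration of 1 with 9-BBN and NaOH/H2O2 work-up gives (3R)-3,7-dimethyloct-6-ene-1,3-diol F1. TEMPO/PhI(OAc)2 in MeCN/H2O gives (3R)-3-hydroxy-3,7-dimethyloct-6-enoic acid F2, and Me3SiCHN2 gives methyl (3R)-3-hydroxy-3,7-dimethyloct-6-enoate F3. Alcohol 9 is converted with CBr4/PPh3 into (2Z,6E,10Z)-1-bromo-3-{[(tert-butyldimethylsilyl)oxy]methyl}-11-iodo-7-methyldodeca-2,6,10-triene F4. Fráter–Seebach alkylation of the dianion of F3 (LiN(i-Pr)2, 2.2 equiv, THF/DMPU, −78 to −20 °C) with F4 gives methyl (2R,3R)-2-[(2Z,6E,10Z)-3-{[(tert-butyldimethylsilyl)oxy]methyl}-11-iodo-7-methyldodeca-2,6,10-trien-1-yl]-3-hydroxy-3,7-dimethyloct-6-enoate F5; the electrophile enters the lithium chelate anti to the larger carbinol substituent, and the minor epimer is separated. i-Bu2AlH at −78 °C gives (2R,3R)-2-[(2Z,6E,10Z)-3-{[(tert-butyldimethylsilyl)oxy]methyl}-11-iodo-7-methyldodeca-2,6,10-trien-1-yl]-3-hydroxy-3,7-dimethyloct-6-enal F6. Ph3P=CH2 gives (3S,4R)-3-[(2Z,6E,10Z)-3-{[(tert-butyldimethylsilyl)oxy]methyl}-11-iodo-7-methyldodeca-2,6,10-trien-1-yl]-4,8-dimethylnona-1,7-dien-4-ol F7. 9-BBN adds to the vinyl group to give 9-{(3R,4R)-4-hydroxy-3-[(2Z,6E,10Z)-3-{[(tert-butyldimethylsilyl)oxy]methyl}-11-iodo-7-methyldodeca-2,6,10-trien-1-yl]-4,8-dimethylnon-7-en-1-yl}-9-borabicyclo[3.3.1]nonane F8. Intramolecular B-alkyl Suzuki–Miyaura coupling with the (Z)-alkenyl iodide (Pd(dppf)Cl2, AsPh3, Cs2CO3, DMF/THF/H2O, high dilution) forms C12–C13 with retention and gives 13.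

Step 4 (Z-selectivity of the Wittig reaction with an oxido ylide). The anionic oxygen on the ylide can erode or reverse the alkoxy-ketone Z preference. The fallback is a Horner–Wittig sequence with separation of diastereomers; it sets out from 8 and comes back at 9. The dilithio derivative of 2-(diphenylphosphoryl)ethanol (n-BuLi, 2 equiv, THF, −78 °C) adds to 8, and chromatography isolates rac-(2S,3R,6E,10Z)-3-{[(tert-butyldimethylsilyl)oxy]methyl}-2-(diphenylphosphoryl)-11-iodo-7-methyldodeca-6,10-diene-1,3-diol F9. Stereospecific syn-elimination with NaH in DMF then gives geometrically pure 9.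

Step 3 (regioselective kinetic enolate alkylation with an allylic chloride). Enolate equilibration towards the silyloxy side, polyalkylation or a sluggish chloride can lower the yield. The fallback uses a stabilised enolate and decarboxylation; it sets out from 5 and comes back at 8. The sodium enolate of methyl 4-[(tert-butyldimethylsilyl)oxy]-3-oxobutanoate (NaH, NaI, THF/DMF) is alkylated by 5 to give methyl 4-[(tert-butyldimethylsilyl)oxy]-2-[(2E,6Z)-7-iodo-3-methylocta-2,6-dien-1-yl]-3-oxobutanoate F10. Krapcho dealkoxycarbonylation (LiCl, DMSO/H2O, 130 °C) then gives 8.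

**Further compounds**
F1 | step 7 | (3R)-3,7-dimethyloct-6-ene-1,3-diol | CC(C)=CCC[C@@](C)(O)CCO
F2 | step 7 | (3R)-3-hydroxy-3,7-dimethyloct-6-enoic acid | CC(C)=CCC[C@@](C)(O)CC(=O)O
F3 | step 7 | methyl (3R)-3-hydroxy-3,7-dimethyloct-6-enoate | CC(C)=CCC[C@@](C)(O)CC(=O)OC
F4 | step 7 | (2Z,6E,10Z)-1-bromo-3-{[(tert-butyldimethylsilyl)oxy]methyl}-11-iodo-7-methyldodeca-2,6,10-triene | BrC/C=C(\CO[Si](C)(C)C(C)(C)C)CC/C=C(\C)CC/C=C(/C)I
F5 | step 7 | methyl (2R,3R)-2-[(2Z,6E,10Z)-3-{[(tert-butyldimethylsilyl)oxy]methyl}-11-iodo-7-methyldodeca-2,6,10-trien-1-yl]-3-hydroxy-3,7-dimethyloct-6-enoate | CC(C)=CCC[C@@](C)(O)[C@H](C(=O)OC)C/C=C(\CO[Si](C)(C)C(C)(C)C)CC/C=C(\C)CC/C=C(/C)I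
F6 | step 7 | (2R,3R)-2-[(2Z,6E,10Z)-3-{[(tert-butyldimethylsilyl)oxy]methyl}-11-iodo-7-methyldodeca-2,6,10-trien-1-yl]-3-hydroxy-3,7-dimethyloct-6-enal | CC(C)=CCC[C@@](C)(O)[C@H](C=O)C/C=C(\CO[Si](C)(C)C(C)(C)C)CC/C=C(\C)CC/C=C(/C)I
F7 | step 7 | (3S,4R)-3-[(2Z,6E,10Z)-3-{[(tert-butyldimethylsilyl)oxy]methyl}-11-iodo-7-methyldodeca-2,6,10-trien-1-yl]-4,8-dimethylnona-1,7-dien-4-ol | CC(C)=CCC[C@@](C)(O)[C@H](C=C)C/C=C(\CO[Si](C)(C)C(C)(C)C)CC/C=C(\C)CC/C=C(/C)I
F8 | step 7 | 9-{(3R,4R)-4-hydroxy-3-[(2Z,6E,10Z)-3-{[(tert-butyldimethylsilyl)oxy]methyl}-11-iodo-7-methyldodeca-2,6,10-trien-1-yl]-4,8-dimethylnon-7-en-1-yl}-9-borabicyclo[3.3.1]nonane | CC(C)=CCC[C@@](C)(O)[C@H](CCB1C2CCCC1CCC2)C/C=C(\CO[Si](C)(C)C(C)(C)C)CC/C=C(\C)CC/C=C(/C)I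
F9 | step 4 | rac-(2S,3R,6E,10Z)-3-{[(tert-butyldimethylsilyl)oxy]methyl}-2-(diphenylphosphoryl)-11-iodo-7-methyldodeca-6,10-diene-1,3-diol (one enantiomer drawn) | OC[C@H](P(=O)(c1ccccc1)c1ccccc1)[C@](O)(CO[Si](C)(C)C(C)(C)C)CC/C=C(\C)CC/C=C(/C)I
F10 | step 3 | methyl 4-[(tert-butyldimethylsilyl)oxy]-2-[(2E,6Z)-7-iodo-3-methylocta-2,6-dien-1-yl]-3-oxobutanoate (racemic) | COC(=O)C(C/C=C(\C)CC/C=C(/C)I)C(=O)CO[Si](C)(C)C(C)(C)C
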